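**Plan**
- Numbering (labdane): ring A = C1–C5 + C10, ring B = C5–C10. C18 methyl and C19 acid sit on C4, C20 methyl on C10, C17 acid on C8, side chain C11–C16 on C9.
- Retrosynthesis: cut C12–C13 (butenolide off). Tie the C17 carboxyl to O–C12 as a δ-lactone and add a C8=C9 double bond. Then cut C5–C10 and C6–C7 together (retro-Diels–Alder), and finally C8–C9, C10–C20 and C3–C4 of the open chain.
- Enabling feature: in ring B the carboxyl-bearing C8 and the arm-bearing C9 are neighbours. C7=C8–C9=C10 can therefore be an electron-poor 2-acyl diene whose inner carbons are clamped s-cis in a temporary six-membered lactone (C8–C17–O–C12–C11–C9). C1–C4 of ring A is exactly the four-carbon tether from diene end C10 to a vinyl group C5=C6 on quaternary C4.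
- Forward: the chain is joined at C3–C4 (copper allylic alkylation), C10–C20 (carbomagnesiation) and C8–C9 (Stille), and the lactone closes. Rings A and B then arise together in one cycloaddition. C8=C9 is reduced, the lactone is opened, and the butenolide is joined last at C12.
- Stereochemistry: C4 comes from the catalytic enantioselective allylic alkylation. C5 and C10 are relayed from C4 and from the E geometry of C9=C10. C9 is set by axial protonation in the dissolving-metal reduction and C8 by equilibration to the equatorial acyl group.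

Key step: step 10

Assumption: the antipode of the amino-acid-derived ligand in step 5 is chosen so that the alkyl group enters the face of 8 that gives (S)-10; both antipodes are accessible from the L- and D-amino acids.

Step 1
Reactants: 1 4-(tert-butyldimethylsilyloxy)but-1-yne; 2 1-chloro-3-iodopropane
Product: 3 tert-butyl[(7-chlorohept-3-yn-1-yl)oxy]dimethylsilane
Conditions: n-BuLi, THF, −78 °C; 2, DMPU, −78 °C → rt
Reagents that add atoms: none
Why: SN2 alkylation of the lithium acetylide occurs only at the C–I end of the dihalide because iodide is by far the better leaving group.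

Step 2
Reactants: 3 tert-butyl[(7-chlorohept-3-yn-1-yl)oxy]dimethylsilane
Product: 4 tert-butyl[(7-iodohept-3-yn-1-yl)oxy]dimethylsilane
Conditions: NaI, acetone, reflux
Reagents that add atoms: sodium iodide [Na+].[I-]
Why: The Finkelstein halide exchange is driven by precipitation of NaCl from acetone.

Step 3
Reactants: 5 glycolaldehyde dimer (1,4-dioxane-2,5-diol); 6 tert-butyl 2-(triphenylphosphoranylidene)propanoate
Product: 7 tert-butyl (E)-4-hydroxy-2-methylbut-2-enoate
Conditions: CH2Cl2, reflux
Reagents that add atoms: none
Why: Wittig olefination of monomeric glycolaldehyde (released from the dimer on warming) with a stabilised α-methyl ylide should give the (E)-trisubstituted enoate.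

Step 4
Reactants: 7 tert-butyl (E)-4-hydroxy-2-methylbut-2-enoate
Product: 8 tert-butyl (E)-4-[(diethoxyphosphoryl)oxy]-2-methylbut-2-enoate
Conditions: ClP(O)(OEt)2, Et3N, DMAP (cat.), CH2Cl2, 0 °C → rt
Reagents that add atoms: diethyl chlorophosphate CCOP(=O)(Cl)OCC
Why: O-phosphorylation of the primary allylic alcohol installs the leaving group needed for copper-catalysed allylic substitution without touching the alkene geometry.

Step 5
Reactants: 4 tert-butyl[(7-iodohept-3-yn-1-yl)oxy]dimethylsilane; 8 tert-butyl (E)-4-[(diethoxyphosphoryl)oxy]-2-methylbut-2-enoate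
Product: 10 tert-butyl (S)-9-(tert-butyldimethylsilyloxy)-2-ethenyl-2-methylnon-6-ynoate, via dialkylzinc 9 (not isolated)
Conditions: 4, Et2Zn (neat), CuI (cat.), 50 °C, volatiles off in vacuo; then 8, (CuOTf)2·C6H6 (5 mol %), chiral amino-acid Schiff-base dipeptide amide ligand (10 mol %), THF, −15 °C; aq. NH4Cl/HCl
Reagents that add atoms: none
Why: Iodine–zinc exchange gives the dialkylzinc, and copper-catalysed enantioselective SN2′ allylic alkylation of the γ-phosphoryloxy enoate places the alkyl group on the α-carbon, which creates quaternary C4 with its vinyl group while the chiral ligand on copper selects the alkene face.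

Step 6
Reactants: 10 tert-butyl (S)-9-(tert-butyldimethylsilyloxy)-2-ethenyl-2-methylnon-6-ynoate
Product: 11 tert-butyl (S)-2-ethenyl-9-hydroxy-2-methylnon-6-ynoate
Conditions: CSA (10 mol %), MeOH, 0 °C → rt
Reagents that add atoms: none
Why: Acid-catalysed methanolysis removes the primary silyl ether while the hindered tert-butyl ester stays intact.

Step 7
Reactants: 11 tert-butyl (S)-2-ethenyl-9-hydroxy-2-methylnon-6-ynoate
Product: 13 tert-butyl (2S,6E)-2-ethenyl-9-hydroxy-7-iodo-2,6-dimethylnon-6-enoate, via oxamagnesacycle 12 (not isolated)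
Conditions: MeMgBr (5 equiv), Fe(acac)3 (15 mol %), THF, 0 °C → rt; I2, THF, −40 → 0 °C; aq. NH4Cl, Na2S2O3
Reagents that add atoms: methylmagnesium bromide C[Mg]Br; iodine II
Why: Alkoxide-directed iron-catalysed syn-carbomagnesiation of the homopropargylic alcohol puts methyl on the distal carbon C10 and magnesium on C9 in a five-membered chelate, and iodinolysis with retention gives the tetrasubstituted alkene with C20 cis to iodine, the pivalate-like tert-butyl ester being too hindered to react.

Step 8
Reactants: 14 methyl propiolate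
Product: 15 methyl 2-(tributylstannyl)prop-2-enoate
Conditions: Bu3SnH, Pd(PPh3)4 (1 mol %), THF, 0 °C → rt
Reagents that add atoms: tributyltin hydride CCCC[SnH](CCCC)CCCC
Why: Palladium-catalysed syn-hydrostannation of an alkynoate delivers tin to the α-carbon because hydride goes to the electrophilic β-carbon.

Step 9
Reactants: 13 tert-butyl (2S,6E)-2-ethenyl-9-hydroxy-7-iodo-2,6-dimethylnon-6-enoate; 15 methyl 2-(tributylstannyl)prop-2-enoate
Product: 17 tert-butyl (2S,6E)-2-ethenyl-2-methyl-6-(3-methylidene-2-oxooxan-4-ylidene)heptanoate, via hydroxy diene ester 16 (not isolated)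
Conditions: Pd(PPh3)4 (5 mol %), CuI (20 mol %), CsF (2 equiv), DMF, 45 °C; crude: CSA (10 mol %), 4 Å MS, CH2Cl2, rt
Reagents that add atoms: none
Why: Copper- and fluoride-accelerated Stille coupling forms C8–C9 with retention of the C9=C10 geometry, and acid-catalysed lactonisation of C12–OH onto the C17 methyl ester closes the six-membered ring that clamps the diene s-cis.

Step 10
Reactants: 17 tert-butyl (2S,6E)-2-ethenyl-2-methyl-6-(3-methylidene-2-oxooxan-4-ylidene)heptanoate
Product: 18 tert-butyl 13,14,15,16-tetranorlabd-8-en-17,12-olid-19-oate (trans-decalin, 5α-H, 10β-Me, 4α-Me, 4β-CO2tBu, C8=C9 inside the δ-lactone)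
Conditions: PhMe (5 mM), BHT (0.1 equiv), degassed, sealed vessel, 165 °C
Reagents that add atoms: none
Why: The reaction is a concerted but asynchronous thermal [4+2] cycloaddition in the inverse-demand sense: the lactone carbonyl on C8 lowers the diene LUMO and makes C7 the electrophilic end, which matches the nucleophilic CH2 terminus C6 of the vinyl group, so C6–C7 bonding leads and the crowded C5–C10 bond follows in the same step. The closest known reaction types are the intramolecular Diels–Alder reaction of 1,7,9-decatrienes that carry a 2-alkoxycarbonyl diene and the cycloaddition of ring-clamped bis-exocyclic (o-quinodimethane-like) dienes bearing a methyl group on the tethered terminus to unactivated vinyl groups. Ring B closes as the six-membered cycloadduct ring (C5–C10) and ring A closes at the same time in the fused mode through the C1–C4 tether folded as a chair, which excludes the bridged regioisomer. C10 is fixed by suprafacial addition to the E-configured C9=C10 bond (tether outside, C20 methyl inside) and C5 by the tether-exo transition state, in which quaternary C4 points away from the lactone ring and the C11 methylene, so that H-5 and C20 end up anti (trans-decalin). The absolute sense comes from (S)-C4: in the chair-like fold the flat, smaller ester takes the axial site syn to C20 and the C18 methyl the equatorial one, which selects one face of the vinyl group. The step needs periselectivity over dimerisation and over the 1,5-hydrogen shift from C20 to C7, and high dilution, the radical inhibitor, the s-cis clamp and the short tether are there to secure it.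

Step 11
Reactants: 18 tert-butyl 13,14,15,16-tetranorlabd-8-en-17,12-olid-19-oate
Product: 21 tert-butyl (8β-H,9α-H)-13,14,15,16-tetranorlabdan-17,12-olid-19-oate (trans-fused δ-lactone), via lithium enolate 19 (not isolated), via 8-epi lactone 20 (not isolated)
Conditions: Li, NH3(l)/THF, t-BuOH (1 equiv), −78 °C; isoprene, solid NH4Cl; crude: KOtBu (0.3 equiv), THF/t-BuOH, 0 °C → rt
Reagents that add atoms: none
Why: In this dissolving-metal (Birch-type) conjugate reduction the C9 carbanion is protonated axially on the α face opposite C20 (9α-H, side arm equatorial), the surviving lactone enolate protects C17 from over-reduction, and alkoxide equilibration moves C17 from the axial site, where it clashes with C20, to the equatorial one (8β-H).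

Step 12
Reactants: 21 tert-butyl (8β-H,9α-H)-13,14,15,16-tetranorlabdan-17,12-olid-19-oate
Product: 23 19-tert-butyl 17-(4-methoxybenzyl) 12-hydroxy-13,14,15,16-tetranorlabdane-17,19-dioate, via potassium carboxylate 22 (not isolated)
Conditions: KOH (1.1 equiv), THF/H2O, 40 °C; evaporate, PhMe azeotrope; PMBCl, Bu4NI (cat.), DMF, rt
Reagents that add atoms: potassium hydroxide [K+].[OH-]; 4-methoxybenzyl chloride COc1ccc(CCl)cc1
Why: Saponification of the accessible δ-lactone (the axial, neopentyl-type tert-butyl ester is inert) followed by SN2 O-alkylation of the carboxylate frees C12–OH and puts an acid-labile ester on C17 without disturbing the already equilibrated C8.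

Step 13
Reactants: 23 19-tert-butyl 17-(4-methoxybenzyl) 12-hydroxy-13,14,15,16-tetranorlabdane-17,19-dioate
Product: 24 19-tert-butyl 17-(4-methoxybenzyl) 12-iodo-13,14,15,16-tetranorlabdane-17,19-dioate
Conditions: I2, PPh3, imidazole, CH2Cl2, 0 °C → rt
Reagents that add atoms: iodine II
Why: The Appel reaction converts the unhindered primary alcohol into the iodide quickly under nearly neutral conditions, which limits the time available for relactonisation.

Step 14
Reactants: 24 19-tert-butyl 17-(4-methoxybenzyl) 12-iodo-13,14,15,16-tetranorlabdane-17,19-dioate; 25 3-bromofuran-2(5H)-one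
Product: 27 19-tert-butyl 17-(4-methoxybenzyl) labd-13-en-16,15-olide-17,19-dioate, via alkylzinc iodide 26 (not isolated)
Conditions: Zn dust (BrCH2CH2Br, TMSCl activation), DMA, 40 °C; 25, Pd2(dba)3 (2.5 mol %), SPhos (10 mol %), THF/DMA, rt
Reagents that add atoms: none
Why: Zinc insertion into the primary C–I bond and Negishi sp3–sp2 cross-coupling with the α-bromobutenolide form C12–C13 under neutral conditions that leave both esters, C8 and the base-sensitive butenolide untouched.

Step 15
Reactants: 27 19-tert-butyl 17-(4-methoxybenzyl) labd-13-en-16,15-olide-17,19-dioate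
Product: 28 labd-13-en-16,15-olide-17,19-dioic acid (CNP0478950.1; 4α-Me, 4β-CO2H, 5α-H, 8β-H, 9α-H, 10β-Me)
Conditions: TFA/CH2Cl2 (1:2), anisole, 0 °C → rt
Reagents that add atoms: none
Why: Acidolysis ionises both the tert-butyl and the 4-methoxybenzyl ester at the alkyl–oxygen bond, so steric hindrance at C19 does not matter, and the butenolide and all stereocentres are inert to acid.

**Compound list**
1 | 4-(tert-butyldimethylsilyloxy)but-1-yne | C#CCCO[Si](C)(C)C(C)(C)C | starting material
2 | 1-chloro-3-iodopropane | ClCCCI | starting material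
3 | tert-butyl[(7-chlorohept-3-yn-1-yl)oxy]dimethylsilane | ClCCCC#CCCO[Si](C)(C)C(C)(C)C | intermediate
4 | tert-butyl[(7-iodohept-3-yn-1-yl)oxy]dimethylsilane | ICCCC#CCCO[Si](C)(C)C(C)(C)C | intermediate
5 | glycolaldehyde dimer | OC1COC(O)CO1 | starting material
6 | tert-butyl 2-(triphenylphosphoranylidene)propanoate | CC(C(=O)OC(C)(C)C)=P(c1ccccc1)(c1ccccc1)c1ccccc1 | starting material
7 | tert-butyl (E)-4-hydroxy-2-methylbut-2-enoate | C/C(=C\CO)C(=O)OC(C)(C)C | intermediate
8 | tert-butyl (E)-4-[(diethoxyphosphoryl)oxy]-2-methylbut-2-enoate | C/C(=C\COP(=O)(OCC)OCC)C(=O)OC(C)(C)C | intermediate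
9 | bis[7-(tert-butyldimethylsilyloxy)hept-4-yn-1-yl]zinc | CC(C)(C)[Si](C)(C)OCCC#CCCC[Zn]CCCC#CCCO[Si](C)(C)C(C)(C)C | intermediate
10 | tert-butyl (S)-9-(tert-butyldimethylsilyloxy)-2-ethenyl-2-methylnon-6-ynoate | CC(C)(C)[Si](C)(C)OCCC#CCCC[C@](C)(C(=O)OC(C)(C)C)C=C | intermediate
11 | tert-butyl (S)-2-ethenyl-9-hydroxy-2-methylnon-6-ynoate | OCCC#CCCC[C@](C)(C(=O)OC(C)(C)C)C=C | intermediate
12 | five-membered oxamagnesacycle (Mg on C9 and on O–C12, C20 cis to Mg) | [Mg]1OCC/C1=C(/C)CCC[C@](C)(C(=O)OC(C)(C)C)C=C | intermediate
13 | tert-butyl (2S,6E)-2-ethenyl-9-hydroxy-7-iodo-2,6-dimethylnon-6-enoate | OCC/C(I)=C(/C)CCC[C@](C)(C(=O)OC(C)(C)C)C=C | intermediate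
14 | methyl propiolate | C#CC(=O)OC | starting material
15 | methyl 2-(tributylstannyl)prop-2-enoate | C=C(C(=O)OC)[Sn](CCCC)(CCCC)CCCC | intermediate
16 | tert-butyl (2S,6E)-2-ethenyl-7-(2-hydroxyethyl)-8-(methoxycarbonyl)-2,6-dimethylnona-6,8-dienoate | OCC/C(C(=C)C(=O)OC)=C(/C)CCC[C@](C)(C(=O)OC(C)(C)C)C=C | intermediate
17 | tert-butyl (2S,6E)-2-ethenyl-2-methyl-6-(3-methylidene-2-oxooxan-4-ylidene)heptanoate | C=C1C(=O)OCC/C1=C(/C)CCC[C@](C)(C(=O)OC(C)(C)C)C=C | intermediate
18 | tert-butyl 13,14,15,16-tetranorlabd-8-en-17,12-olid-19-oate | C[C@]12CCC[C@](C)(C(=O)OC(C)(C)C)[C@@H]1CCC3=C2CCOC3=O | intermediate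
19 | lithium enolate of the saturated lactone (9α-H, C8=C17 enolate) | C[C@]12CCC[C@](C)(C(=O)OC(C)(C)C)[C@@H]1CCC3=C([O-])OCC[C@@H]32.[Li+] | intermediate
20 | 8-epi (8α-H, cis-fused) lactone | C[C@]12CCC[C@](C)(C(=O)OC(C)(C)C)[C@@H]1CC[C@H]3[C@@H]2CCOC3=O | intermediate
21 | tert-butyl (8β-H,9α-H)-13,14,15,16-tetranorlabdan-17,12-olid-19-oate | C[C@]12CCC[C@](C)(C(=O)OC(C)(C)C)[C@@H]1CC[C@@H]3[C@@H]2CCOC3=O | intermediate
22 | potassium 19-tert-butoxy-12-hydroxy-19-oxo-13,14,15,16-tetranorlabdan-17-oate | C[C@]12CCC[C@](C)(C(=O)OC(C)(C)C)[C@@H]1CC[C@@H](C(=O)[O-])[C@@H]2CCO.[K+] | intermediate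
23 | 19-tert-butyl 17-(4-methoxybenzyl) 12-hydroxy-13,14,15,16-tetranorlabdane-17,19-dioate | C[C@]12CCC[C@](C)(C(=O)OC(C)(C)C)[C@@H]1CC[C@@H](C(=O)OCc3ccc(OC)cc3)[C@@H]2CCO | intermediate
24 | 19-tert-butyl 17-(4-methoxybenzyl) 12-iodo-13,14,15,16-tetranorlabdane-17,19-dioate | C[C@]12CCC[C@](C)(C(=O)OC(C)(C)C)[C@@H]1CC[C@@H](C(=O)OCc3ccc(OC)cc3)[C@@H]2CCI | intermediate
25 | 3-bromofuran-2(5H)-one | O=C1OCC=C1Br | starting material
26 | C12 alkylzinc iodide of 24 | C[C@]12CCC[C@](C)(C(=O)OC(C)(C)C)[C@@H]1CC[C@@H](C(=O)OCc3ccc(OC)cc3)[C@@H]2CC[Zn]I | intermediate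
27 | 19-tert-butyl 17-(4-methoxybenzyl) labd-13-en-16,15-olide-17,19-dioate | C[C@]12CCC[C@](C)(C(=O)OC(C)(C)C)[C@@H]1CC[C@@H](C(=O)OCc3ccc(OC)cc3)[C@@H]2CCC4=CCOC4=O | intermediate
28 | labd-13-en-16,15-olide-17,19-dioic acid (CNP0478950.1) | C[C@]12CCC[C@](C)(C(=O)O)[C@@H]1CC[C@@H](C(=O)O)[C@@H]2CCC1=CCOC1=O | target

Total step count: 15. Longest linear sequence: 12 (steps 1, 2, 5, 6, 7, 9, 10, 11, 12, 13, 14, 15).

**Steps most likely to fail**

**Step 10.**
- Risk: at the temperature the cycloaddition needs, the suprafacial 1,5-hydrogen shift from the inside C20 methyl to C7 may compete. The two chair folds of the tether (ester axial versus methyl axial at C4) may also be poorly discriminated, which would erode facial selectivity.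
- Fallback: it sets out from 17 and comes back at 18. It changes the oxidation level and the activation mode so that the same two bonds form at low temperature.
- DIBAL-H (1.1 equiv, CH2Cl2, −78 °C) reduces only the lactone carbonyl to the lactol tert-butyl (2S,6E)-2-ethenyl-6-(2-hydroxy-3-methylideneoxan-4-ylidene)-2-methylheptanoate F1.
- Ionisation with TMSOTf and 2,6-di-tert-butyl-4-methylpyridine at −78 °C gives the ring-clamped vinyl oxocarbenium ion. This cationic diene is strongly electrophilic at C7 and should undergo an ionic Diels–Alder reaction with the vinyl group.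
- Aqueous quench gives the tricyclic allylic lactol tert-butyl 17-hydroxy-12,17-epoxy-13,14,15,16-tetranorlabd-8-en-19-oate F2, and MnO2 oxidises it to 18.

**Step 9.**
- Risk: slow transmetalation between the tetrasubstituted iodide and the electron-poor, α-branched stannane may let protodestannylation and homocoupling take over. The acid used for ring closure may also isomerise the diene.
- Fallback: it sets out from 13 and comes back at 17. It builds the lactone carbonyl by oxidation instead of transesterification.
- Stille coupling of 13 with the more nucleophilic 2-(tributylstannyl)prop-2-en-1-ol gives the dienediol tert-butyl (2S,6E)-2-ethenyl-7-(2-hydroxyethyl)-8-(hydroxymethyl)-2,6-dimethylnona-6,8-dienoate F3.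
- Excess MnO2 oxidises only the allylic alcohol. The enal is trapped by C12–OH as the lactol, and this is oxidised further in the same flask to 17 under neutral conditions.

**Step 7.**
- Risk: regiocontrol of the carbomagnesiation may be lost, the excess Grignard reagent may attack the ester, or low-valent iron may isomerise the terminal alkene.
- Fallback: it sets out from 11 and comes back at 17, and it bypasses 13, 15 and 16.
- Esterification of 11 with 2-bromoacrylic acid (DCC, DMAP cat., CH2Cl2, 0 °C) gives the bromoacrylate tert-butyl (S)-9-[(2-bromoprop-2-enoyl)oxy]-2-ethenyl-2-methylnon-6-ynoate F4.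
- With Pd(PPh3)4, methylboronic acid and K2CO3 in dioxane at 70 °C, oxidative addition at C8–Br is followed by syn 6-exo-dig cyclic carbopalladation of the alkyne (C8–C9). Methyl cross-coupling of the resulting C10–palladium bond then places C20 cis to C8 and delivers 17 with the required E geometry.

Further compounds
F1 | step 10 | tert-butyl (2S,6E)-2-ethenyl-6-(2-hydroxy-3-methylideneoxan-4-ylidene)-2-methylheptanoate (anomeric mixture) | C=C1C(O)OCC/C1=C(/C)CCC[C@](C)(C(=O)OC(C)(C)C)C=C
F2 | step 10 | tert-butyl 17-hydroxy-12,17-epoxy-13,14,15,16-tetranorlabd-8-en-19-oate (anomeric mixture) | C[C@]12CCC[C@](C)(C(=O)OC(C)(C)C)[C@@H]1CCC3=C2CCOC3O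
F3 | step 9 | tert-butyl (2S,6E)-2-ethenyl-7-(2-hydroxyethyl)-8-(hydroxymethyl)-2,6-dimethylnona-6,8-dienoate | OCC/C(C(=C)CO)=C(/C)CCC[C@](C)(C(=O)OC(C)(C)C)C=C
F4 | step 7 | tert-butyl (S)-9-[(2-bromoprop-2-enoyl)oxy]-2-ethenyl-2-methylnon-6-ynoate | C=C(Br)C(=O)OCCC#CCCC[C@](C)(C(=O)OC(C)(C)C)C=C
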